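**Plan**

- Ring A is numbered C1 (carries the benzylic carbon), C3 (OMe), C5 (OH), C6 (O-aryl). C1, C3 and C5 are the alternate carbonyl carbons of a triketide, and C6 is the methylene carbon of an aryloxymethyl ketone placed to attack C1; this is what allows an aldol folding.
- Retrosynthesis: cut the palmitate C–O bond, then the C6–C1 bond of ring A. This gives an open 7-aryloxy-1,1,4-trimethoxyhept-3-ene-2,6-dione, with C3 masked as methyl enol ether and the benzylic carbon as dimethyl acetal. The chain is then cut at C1–C2 (acetylide plus Weinreb amide), at C3–C4 (acetylide plus epoxide) and at the O–C6 ether (phenoxide plus epichlorohydrin).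
- Forward: ring B is orcinol. Its mono-MOM ether is joined to C6 while C6 is still sp3, and the chain is grown from C6 to C1 in a line. Ring A is closed last by aldol aromatisation, followed by acetal hydrolysis, reduction, MOM removal and esterification.
- Stereochemistry: the target has no stereocentre. The only stereo element on the way is the E enol ether, set under thermodynamic control. The racemic carbinol carbon from epichlorohydrin is oxidised away before ring closure.

Key step: step 8

Remark: racemic epichlorohydrin is taken, since its stereocentre becomes the C5 carbonyl carbon; compounds 4, 5, 8, 9 and 10 are therefore racemates.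

**Route**

Step 1
Reactants: 1 orcinol
Product: 2 3-(methoxymethoxy)-5-methylphenol
Conditions: MOMCl (0.4 equiv), K2CO3 (0.5 equiv), acetone, 0 °C to rt; excess 1 recovered
Reagents that add atoms: chloromethyl methyl ether, COCCl
Why: Williamson-type O-alkylation of a phenoxide with an alkoxymethyl chloride, in which the excess of diol should make the mono-ether the main product.

Step 2
Reactants: 2 3-(methoxymethoxy)-5-methylphenol; 3 epichlorohydrin (racemic, threefold excess)
Product: 4 2-{[3-(methoxymethoxy)-5-methylphenoxy]methyl}oxirane (racemic)
Conditions: K2CO3, MeCN, 80 °C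
Reagents that add atoms: none
Why: Williamson ether synthesis of an aryl glycidyl ether, which places the ring-B oxygen on the future C6 at an sp3 carbon; the new stereocentre is racemic and is erased in step 7.

Step 3
Reactants: 4 2-{[3-(methoxymethoxy)-5-methylphenoxy]methyl}oxirane
Product: 5 1-[3-(methoxymethoxy)-5-methylphenoxy]pent-4-yn-2-ol (racemic)
Conditions: LiC≡CH·H2NCH2CH2NH2, DMSO, rt; then H2O
Reagents that add atoms: lithium acetylide (ethylenediamine complex), [Li]C#C
Why: SN2 opening of a terminal epoxide by an acetylide at the unsubstituted carbon, which forms the future C3–C4 bond and leaves the MOM ether untouched.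

Step 4
Reactants: 6 methyl dimethoxyacetate
Product: 7 N,2,2-trimethoxy-N-methylacetamide
Conditions: MeNH(OMe)·HCl, i-PrMgCl, THF, −20 to 0 °C
Reagents that add atoms: N,O-dimethylhydroxylamine hydrochloride, CNOC.Cl
Why: Weinreb amide formation by aminolysis of an ester with the magnesium amide of N,O-dimethylhydroxylamine, to which the acetal is inert.

Step 5
Reactants: 5 1-[3-(methoxymethoxy)-5-methylphenoxy]pent-4-yn-2-ol; 7 N,2,2-trimethoxy-N-methylacetamide
Product: 9 6-hydroxy-1,1-dimethoxy-7-[3-(methoxymethoxy)-5-methylphenoxy]hept-3-yn-2-one (racemic), via dilithiated alkynol 8 (not isolated)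
Conditions: n-BuLi (2.05 equiv), THF, −78 °C; then 7, −78 to −20 °C; then AcOH, −78 °C
Reagents that add atoms: none
Why: Weinreb ketone synthesis in which only the acetylide carbon of the alkoxide–acetylide dianion adds to the amide, the chelated tetrahedral intermediate prevents over-addition, and the cold acidic quench keeps the liberated amine from adding to the ynone; this forms the future C1–C2 bond.

Step 6
Reactants: 9 6-hydroxy-1,1-dimethoxy-7-[3-(methoxymethoxy)-5-methylphenoxy]hept-3-yn-2-one
Product: 10 (3E)-6-hydroxy-1,1,4-trimethoxy-7-[3-(methoxymethoxy)-5-methylphenoxy]hept-3-en-2-one (racemic)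
Conditions: NaOMe (0.2 equiv), MeOH, 0 °C to rt
Reagents that add atoms: methanol, CO
Why: Base-catalysed oxa-Michael addition of methanol to the ynone at the β-carbon (future C3); reversible addition–elimination under methoxide should settle the enol ether in the more stable E geometry (methoxy anti to the acyl group), which holds the future C1 and C4 cis.

Step 7
Reactants: 10 (3E)-6-hydroxy-1,1,4-trimethoxy-7-[3-(methoxymethoxy)-5-methylphenoxy]hept-3-en-2-one
Product: 11 (3E)-1,1,4-trimethoxy-7-[3-(methoxymethoxy)-5-methylphenoxy]hept-3-ene-2,6-dione
Conditions: Dess–Martin periodinane, pyridine, CH2Cl2, 0 °C to rt; crude product used promptly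
Reagents that add atoms: none
Why: Dess–Martin oxidation of a secondary alcohol under buffered, non-acidic conditions that should spare acetal, enol ether and MOM ether; it removes the only stereocentre and sets the C5 carbonyl.

Step 8
Reactants: 11 (3E)-1,1,4-trimethoxy-7-[3-(methoxymethoxy)-5-methylphenoxy]hept-3-ene-2,6-dione
Product: 14 3-(dimethoxymethyl)-5-methoxy-2-[3-(methoxymethoxy)-5-methylphenoxy]phenol, via cyclic aldol adduct 12 (not isolated), via cyclohexadienone 13 (not isolated)
Conditions: K2CO3 (2 equiv), degassed MeOH (0.02 M), rt to 40 °C, Ar; then pH 7 phosphate buffer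
Reagents that add atoms: none
Why: In carbonate-buffered methanol part of 11 stays un-ionised at C4, and reversible enolisation of the C5 ketone toward the aryloxy-bearing carbon C6 lets that carbon add to the C1 ketone, which the adjacent dimethoxymethyl group activates; aldol adduct 12 loses water to dienone 13, whose C4 proton shifts to oxygen, and this aromatisation makes the sequence irreversible. The reaction type is the base-induced aldol aromatisation of 2,4,6-triketones and their mono enol ethers, the laboratory counterpart of polyketide folding (diacetylacetone to orcinol). Ring A closes in a 6-(enolendo)-exo-trig aldol that forms the C6–C1 bond. No stereocentre remains, since the two of 12 vanish on aromatisation. The step needs one C–C closure out of several conceivable condensations: the most acidic carbon C4 could only form a four-membered ring, the tertiary acetal C–H would give a quaternary adduct that cannot aromatise and so reverts, and the E enol ether holds C1 and C4 cis. The C3 methoxy and C5 hydroxy groups are distinct from the outset because only C3 was masked, and methanol as solvent makes any alkoxide exchange at C3 degenerate.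

Step 9
Reactants: 14 3-(dimethoxymethyl)-5-methoxy-2-[3-(methoxymethoxy)-5-methylphenoxy]phenol
Product: 15 3-hydroxy-5-methoxy-2-[3-(methoxymethoxy)-5-methylphenoxy]benzaldehyde
Conditions: PPTS (0.1 equiv), acetone/H2O 10:1, rt
Reagents that add atoms: water, O
Why: Acid-catalysed acetal hydrolysis under pyridinium catalysis, mild enough to leave the aryl MOM ether in place, with water in large excess capturing the oxocarbenium ion before ring B can attack it.

Step 10
Reactants: 15 3-hydroxy-5-methoxy-2-[3-(methoxymethoxy)-5-methylphenoxy]benzaldehyde
Product: 16 3-(hydroxymethyl)-5-methoxy-2-[3-(methoxymethoxy)-5-methylphenoxy]phenol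
Conditions: NaBH4, MeOH, 0 °C
Reagents that add atoms: none
Why: Borohydride reduction of an aryl aldehyde to the benzylic alcohol, to which phenol, aryl ethers and MOM ether are inert.

Step 11
Reactants: 16 3-(hydroxymethyl)-5-methoxy-2-[3-(methoxymethoxy)-5-methylphenoxy]phenol
Product: 17 3-(hydroxymethyl)-2-(3-hydroxy-5-methylphenoxy)-5-methoxyphenol
Conditions: HCl (0.5 M in MeOH), rt
Reagents that add atoms: none
Why: Acid-catalysed transacetalisation of the aryl MOM ether to methanol, so that formaldehyde is never free to attack the electron-rich rings; it is placed after the reduction so that no aldehyde or acetal carbon is present to close onto ring B in a Friedel–Crafts sense.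

Step 12
Reactants: 17 3-(hydroxymethyl)-2-(3-hydroxy-5-methylphenoxy)-5-methoxyphenol; 18 palmitic acid
Product: 19 betaethrin H, [3-hydroxy-2-(3-hydroxy-5-methylphenoxy)-5-methoxyphenyl]methyl hexadecanoate
Conditions: PPh3, DIAD, THF, 0 °C to rt
Reagents that add atoms: none
Why: Mitsunobu esterification in which only the primary benzylic alcohol is activated as an oxyphosphonium ion and is displaced by palmitate, the carboxylic acid being far more acidic than the phenols, as is known for phenolic benzyl alcohols.

**Compound list**

1 | orcinol (5-methylbenzene-1,3-diol) | Cc1cc(O)cc(O)c1 | starting material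
2 | 3-(methoxymethoxy)-5-methylphenol | COCOc1cc(C)cc(O)c1 | intermediate
3 | epichlorohydrin (racemic) | ClCC1CO1 | starting material
4 | 2-{[3-(methoxymethoxy)-5-methylphenoxy]methyl}oxirane (racemic) | COCOc1cc(C)cc(OCC2CO2)c1 | intermediate
5 | 1-[3-(methoxymethoxy)-5-methylphenoxy]pent-4-yn-2-ol (racemic) | COCOc1cc(C)cc(OCC(O)CC#C)c1 | intermediate
6 | methyl dimethoxyacetate | COC(OC)C(=O)OC | starting material
7 | N,2,2-trimethoxy-N-methylacetamide | COC(OC)C(=O)N(C)OC | intermediate
8 | dilithiated alkynol: lithium alkoxide and lithium acetylide of 5 (formed in the flask, not isolated) | COCOc1cc(C)cc(OCC(O[Li])CC#C[Li])c1 | intermediate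
9 | 6-hydroxy-1,1-dimethoxy-7-[3-(methoxymethoxy)-5-methylphenoxy]hept-3-yn-2-one (racemic) | COC(OC)C(=O)C#CCC(O)COc1cc(C)cc(OCOC)c1 | intermediate
10 | (3E)-6-hydroxy-1,1,4-trimethoxy-7-[3-(methoxymethoxy)-5-methylphenoxy]hept-3-en-2-one (racemic) | COC(OC)C(=O)/C=C(/OC)CC(O)COc1cc(C)cc(OCOC)c1 | intermediate
11 | (3E)-1,1,4-trimethoxy-7-[3-(methoxymethoxy)-5-methylphenoxy]hept-3-ene-2,6-dione | COC(OC)C(=O)/C=C(/OC)CC(=O)COc1cc(C)cc(OCOC)c1 | intermediate
12 | cyclic aldol adduct: 3-(dimethoxymethyl)-3-hydroxy-5-methoxy-2-[3-(methoxymethoxy)-5-methylphenoxy]cyclohex-4-en-1-one (diastereomer mixture, formed in the flask, not isolated) | COC(OC)C1(O)C=C(OC)CC(=O)C1Oc1cc(C)cc(OCOC)c1 | intermediate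
13 | cyclohexadienone: 3-(dimethoxymethyl)-5-methoxy-2-[3-(methoxymethoxy)-5-methylphenoxy]cyclohexa-2,4-dien-1-one (formed in the flask, not isolated) | COC(OC)C1=C(Oc2cc(C)cc(OCOC)c2)C(=O)CC(OC)=C1 | intermediate
14 | 3-(dimethoxymethyl)-5-methoxy-2-[3-(methoxymethoxy)-5-methylphenoxy]phenol | COC(OC)c1cc(OC)cc(O)c1Oc1cc(C)cc(OCOC)c1 | intermediate
15 | 3-hydroxy-5-methoxy-2-[3-(methoxymethoxy)-5-methylphenoxy]benzaldehyde | O=Cc1cc(OC)cc(O)c1Oc1cc(C)cc(OCOC)c1 | intermediate
16 | 3-(hydroxymethyl)-5-methoxy-2-[3-(methoxymethoxy)-5-methylphenoxy]phenol | OCc1cc(OC)cc(O)c1Oc1cc(C)cc(OCOC)c1 | intermediate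
17 | 3-(hydroxymethyl)-2-(3-hydroxy-5-methylphenoxy)-5-methoxyphenol | OCc1cc(OC)cc(O)c1Oc1cc(C)cc(O)c1 | intermediate
18 | palmitic acid (hexadecanoic acid) | CCCCCCCCCCCCCCCC(=O)O | starting material
19 | betaethrin H | CCCCCCCCCCCCCCCC(=O)OCc1cc(OC)cc(O)c1Oc1cc(C)cc(O)c1 | target

**Count and risks**

Total step count: 12. Longest linear sequence: 11 steps from orcinol (steps 1 to 3 and 5 to 12); step 4 is a one-step side branch.

Steps most likely to fail, in order of risk:

Step 8 (ring closure). Ionisation at the doubly activated C4 methylene may drain 11 into an unreactive vinylogous enolate while the conjugated C1 carbonyl accepts the C6 enolate only slowly. Intermolecular condensation or methoxide cleavage of the C4–C5 bond could then outrun cyclisation. The fallback gives up the enol ether mask and folds the free triketone, a classical polyketide-type cyclisation, at the price of a late selective O-methylation. It sets out from 6 and 2 and returns at 14.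
- Claisen condensation of 6 with acetone (NaOMe, Et2O) would give 1,1-dimethoxypentane-2,4-dione F1.
- Alkylation of 2 with methyl bromoacetate (K2CO3, acetone) would give methyl [3-(methoxymethoxy)-5-methylphenoxy]acetate F2.
- The dianion of F1 (LiN(i-Pr)2, 2.5 equiv, THF, −78 to 0 °C) would be acylated at its terminal methyl carbon by F2 to give 1,1-dimethoxy-7-[3-(methoxymethoxy)-5-methylphenoxy]heptane-2,4,6-trione F3.
- KOH in MeOH would close F3 through the same C6-to-C1 aldol to 5-(dimethoxymethyl)-4-[3-(methoxymethoxy)-5-methylphenoxy]benzene-1,3-diol F4.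
- MeI (1 equiv) with K2CO3 in acetone would methylate the unhindered C3 hydroxyl in preference to the C5 hydroxyl beside the aryloxy group, which gives 14.

Step 7 (oxidation). The free hydroxyl of 10 may close onto the C1 carbonyl as a lactol, which traces of acid could drive on to loss of water and methanol toward a dihydropyranone. The dione, once formed, may also be over-oxidised at its activated methylene or condense on handling. The fallback brings C5 in at the ketone level by a vinylogous Claisen acylation, so that no alcohol has to be oxidised. It sets out from 7 and 2 and returns at 11.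
- 7 with MeC≡CMgBr (THF, 0 °C) would give 1,1-dimethoxypent-3-yn-2-one F5.
- NaOMe in MeOH would add methanol to give (3E)-1,1,4-trimethoxypent-3-en-2-one F6.
- 2 with 2-chloro-N-methoxy-N-methylacetamide (K2CO3, MeCN) would give N-methoxy-2-[3-(methoxymethoxy)-5-methylphenoxy]-N-methylacetamide F7.
- γ-Deprotonation of F6 with LiN(SiMe3)2 (2 equiv, THF, −78 °C) and acylation of the lithium dienolate at its terminal carbon by F7 would give 11.

Step 12 (esterification). A phenoxide may compete with palmitate for the benzylic oxyphosphonium ion, which would lead to benzyl aryl ethers and oligomers, or a phenol may be acylated. The fallback is an enzymatic transesterification: 17 with vinyl palmitate and immobilised Candida antarctica lipase B (tert-amyl alcohol, 45 °C) should acylate only the primary alcohol and lead straight to 19. No new compound is involved.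

**Further compounds**

F1 | step 8 | 1,1-dimethoxypentane-2,4-dione | COC(OC)C(=O)CC(C)=O
F2 | step 8 | methyl [3-(methoxymethoxy)-5-methylphenoxy]acetate | COC(=O)COc1cc(C)cc(OCOC)c1
F3 | step 8 | 1,1-dimethoxy-7-[3-(methoxymethoxy)-5-methylphenoxy]heptane-2,4,6-trione | COC(OC)C(=O)CC(=O)CC(=O)COc1cc(C)cc(OCOC)c1
F4 | step 8 | 5-(dimethoxymethyl)-4-[3-(methoxymethoxy)-5-methylphenoxy]benzene-1,3-diol | COC(OC)c1cc(O)cc(O)c1Oc1cc(C)cc(OCOC)c1
F5 | step 7 | 1,1-dimethoxypent-3-yn-2-one | COC(OC)C(=O)C#CC
F6 | step 7 | (3E)-1,1,4-trimethoxypent-3-en-2-one | COC(OC)C(=O)/C=C(/OC)C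
F7 | step 7 | N-methoxy-2-[3-(methoxymethoxy)-5-methylphenoxy]-N-methylacetamide | CON(C)C(=O)COc1cc(C)cc(OCOC)c1
F0 | step 12 | none | none
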